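Using drimane numbering, the decalin is cut at C5–C10 and C8–C9. Ring B is a 3-methylenecyclohexene (exocyclic C8=C12 conjugated with C6=C7) whose sp3 neighbours C5, C10 and C9 are stereocentres: the signature of a [4+2] adduct between a vinylallene (C5=C6–C7=C8=C12) and an alkene (C9=C10), with C1–C4 of ring A as tether. One intramolecular Diels–Alder reaction of an acyclic 6-silyloxy dodeca-2,8,10,11-tetraenoate therefore closes both carbocycles and sets C5, C9 and C10, relayed from C3, which comes from an asymmetric reverse prenylation. Ester reduction, Mitsunobu coupling with umbelliferone and desilylation complete the target.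

Key step: step 7

Remark: the prenylborane carrying isopinocampheyl groups from (+)-α-pinene is assumed to show its usual si-face preference towards aldehyde 3, which corresponds to the required 6R carbinol (C3 of the target).

Step 1
Reactants: 1 methyl geranate [methyl (2E)-3,7-dimethylocta-2,6-dienoate]
Product: 3 methyl (2E)-3-methyl-6-oxohex-2-enoate, via ozonide 2 (not isolated)
Conditions: O3 (1 equiv, Sudan Red 7B end point), CH2Cl2, −78 °C; then PPh3, −78 °C → rt
Reagents that add atoms: ozone, [O-][O+]=O
Why: Chemoselective ozonolysis, in which electrophilic ozone should consume the electron-rich trisubstituted 6,7-alkene much faster than the ester-deactivated 2,3-alkene, so that stopping at the indicator end point and reducing ozonide 2 with PPh3 leaves the (E)-enoate intact.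

Step 2
Reactants: 3 methyl (2E)-3-methyl-6-oxohex-2-enoate; 4 3-methylbuta-1,2-diene
Product: 7 methyl (2E,6R)-6-hydroxy-3,7,7-trimethylnona-2,8-dienoate, via prenylborane 5 (not isolated), via borinate 6 (not isolated)
Conditions: (−)-Ipc2BH (crystalline, from (+)-α-pinene), 4, THF, −25 °C; then 3, Et2O, −78 °C; NaBO3·4H2O, H2O, rt
Reagents that add atoms: (−)-diisopinocampheylborane, B([C@@H]1C[C@@H]2C[C@H]([C@H]1C)C2(C)C)[C@@H]1C[C@@H]2C[C@H]([C@H]1C)C2(C)C (boron and isopinocampheyl groups are carried by 5 and 6 and leave on oxidation; 7 retains only its hydrogen)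
Why: Brown asymmetric reverse prenylation, in which hydroboration of the allene at its CH2 terminus gives prenylborane 5, which adds through its γ carbon in a closed chair transition state to the aldehyde alone (the ester is inert at −78 °C), the isopinocampheyl groups directing attack to the si face and so setting the 6R carbinol.

Step 3
Reactants: 7 methyl (2E,6R)-6-hydroxy-3,7,7-trimethylnona-2,8-dienoate
Product: 8 methyl (2E,6R)-6-(tert-butyldimethylsilyloxy)-3,7,7-trimethylnona-2,8-dienoate
Conditions: TBSOTf, 2,6-lutidine, CH2Cl2, 0 °C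
Reagents that add atoms: TBSOTf, CC(C)(C)[Si](C)(C)OS(=O)(=O)C(F)(F)F
Why: Silyl ether protection, for which the hindered neopentylic secondary alcohol needs the silyl triflate with a non-nucleophilic pyridine base, conditions that touch neither the ester nor the alkenes.

Step 4
Reactants: 8 methyl (2E,6R)-6-(tert-butyldimethylsilyloxy)-3,7,7-trimethylnona-2,8-dienoate
Product: 10 methyl (2E,6R)-6-(tert-butyldimethylsilyloxy)-3,7,7-trimethyl-8-oxooct-2-enoate, via diol 9 (not isolated)
Conditions: OsO4 (cat.), NaIO4, 2,6-lutidine, dioxane–H2O 3:1, rt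
Reagents that add atoms: OsO4, O=[Os](=O)(=O)=O (oxygen donor, restored by the terminal oxidant NaIO4, [Na+].[O-]I(=O)(=O)=O)
Why: Lemieux–Johnson oxidative cleavage, chosen over a second ozonolysis because OsO4 should dihydroxylate the monosubstituted vinyl group well before the electron-poor trisubstituted enoate, after which periodate cleaves diol 9 to a non-enolisable α,α-dimethyl aldehyde.

Step 5
Reactants: 10 methyl (2E,6R)-6-(tert-butyldimethylsilyloxy)-3,7,7-trimethyl-8-oxooct-2-enoate; 11 iodoform
Product: 13 methyl (2E,6R,8E)-6-(tert-butyldimethylsilyloxy)-9-iodo-3,7,7-trimethylnona-2,8-dienoate, via gem-dichromium carbenoid 12 (not isolated)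
Conditions: CrCl2 (excess), CHI3, THF–dioxane, 0 °C → rt, dark
Reagents that add atoms: CrCl2, Cl[Cr]Cl (chromium and chlorine are carried by 12 only)
Why: Takai olefination, in which carbenoid 12 adds to the aldehyde and eliminates to give the (E)-vinyl iodide selectively, a reaction that tolerates esters and silyl ethers and works on α-quaternary aldehydes.

Step 6
Reactants: 13 methyl (2E,6R,8E)-6-(tert-butyldimethylsilyloxy)-9-iodo-3,7,7-trimethylnona-2,8-dienoate; 14 tributyl(propa-1,2-dien-1-yl)stannane
Product: 15 methyl (2E,6R,8E)-6-(tert-butyldimethylsilyloxy)-3,7,7-trimethyldodeca-2,8,10,11-tetraenoate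
Conditions: Pd2(dba)3 (cat.), AsPh3, CuI (cat.), DMF, rt, dark
Reagents that add atoms: none
Why: Stille cross-coupling, in which oxidative addition of the vinyl iodide, copper-assisted transfer of the allenyl group through its tin-bearing carbon and reductive elimination should give the vinylallene with the (E)-alkene retained, the weakly bound AsPh3 ligand and CuI allowing ambient temperature so that the sensitive product is never heated.

Step 7
Reactants: 15 methyl (2E,6R,8E)-6-(tert-butyldimethylsilyloxy)-3,7,7-trimethyldodeca-2,8,10,11-tetraenoate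
Product: 16 methyl (1R,4aS,6R,8aR)-6-(tert-butyldimethylsilyloxy)-5,5,8a-trimethyl-2-methylidene-1,2,4a,5,6,7,8,8a-octahydronaphthalene-1-carboxylate
Conditions: Me2AlCl (2 equiv), CH2Cl2, −78 °C → rt; aq. NaHCO3
Reagents that add atoms: none
Why: Me2AlCl binds the ester carbonyl and lowers the LUMO of the C9=C10 enoate, which then adds suprafacially in a concerted but asynchronous [4+2] cycloaddition to the s-cis diene C5=C6–C7=C8 of the vinylallene, forming the σ bonds C5–C10 and C8–C9, leaving the orthogonal allene π bond as the exocyclic C8=C12 methylene and creating the ring alkene C6=C7. The closest known reaction types are type 1 intramolecular Diels–Alder reactions of tethered vinylallenes and Lewis acid-promoted cyclisations of undeca-2,8,10-trienoates to trans-fused octalins. Ring B closes as the six-membered cycloadduct itself, and ring A closes as a six-membered ring through the four-carbon tether C1–C4 folded as a chair, C5–C10 being the fusion bond. The cis relation of the C10 methyl group and the C9 ester follows from the (E)-enoate geometry and suprafacial addition, the trans ring fusion (C5–H anti to the C10 methyl) from the ester-endo transition state in which the (E)-diene keeps C4 outside, and the absolute sense of C5, C9 and C10 from the C3 silyloxy group, which prefers the equatorial position of the chair-like tether and thereby selects one diene face. The step thus needs endo and facial selectivity, which should be secured by Lewis acid complexation at low temperature, by the linear sp carbon C8 that presents no substituent of its own to the crowded dienophile, and by the conformational bias of the C3 and C4 substituents, while the (E)-diene flanked by quaternary C4 offers no [1,5]-hydrogen shift and the s-trans-locked product diene cannot react again. The developing 1,3-diaxial contact between the C10 and C4 methyl groups makes this the least certain step.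

Step 8
Reactants: 16 methyl (1R,4aS,6R,8aR)-6-(tert-butyldimethylsilyloxy)-5,5,8a-trimethyl-2-methylidene-1,2,4a,5,6,7,8,8a-octahydronaphthalene-1-carboxylate
Product: 17 [(1R,4aS,6R,8aR)-6-(tert-butyldimethylsilyloxy)-5,5,8a-trimethyl-2-methylidene-1,2,4a,5,6,7,8,8a-octahydronaphthalen-1-yl]methanol
Conditions: LiAlH4, Et2O, 0 °C; aq. NaOH
Reagents that add atoms: none
Why: Hydride reduction of the ester to the primary C11 alcohol, which leaves the non-conjugated diene and the silyl ether alone, does not epimerise C9 under non-equilibrating conditions and is placed before the reducible coumarin lactone enters.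

Step 9
Reactants: 17 [(1R,4aS,6R,8aR)-6-(tert-butyldimethylsilyloxy)-5,5,8a-trimethyl-2-methylidene-1,2,4a,5,6,7,8,8a-octahydronaphthalen-1-yl]methanol; 18 umbelliferone (7-hydroxy-2H-chromen-2-one)
Product: 19 7-{[(1R,4aS,6R,8aR)-6-(tert-butyldimethylsilyloxy)-5,5,8a-trimethyl-2-methylidene-1,2,4a,5,6,7,8,8a-octahydronaphthalen-1-yl]methoxy}-2H-chromen-2-one
Conditions: PPh3, DIAD, THF, 0 → 40 °C
Reagents that add atoms: none
Why: Mitsunobu etherification, in which the primary hydroxyl is activated as an alkoxyphosphonium ion and displaced by the acidic phenol of umbelliferone in an SN2 reaction at the non-stereogenic C11, so no stereocentre is touched.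

Step 10
Reactants: 19 7-{[(1R,4aS,6R,8aR)-6-(tert-butyldimethylsilyloxy)-5,5,8a-trimethyl-2-methylidene-1,2,4a,5,6,7,8,8a-octahydronaphthalen-1-yl]methoxy}-2H-chromen-2-one
Product: 20 7-{[(1R,4aS,6R,8aR)-6-hydroxy-5,5,8a-trimethyl-2-methylidene-1,2,4a,5,6,7,8,8a-octahydronaphthalen-1-yl]methoxy}-2H-chromen-2-one (target CNP0259618.4)
Conditions: HF·pyridine, pyridine, THF, 0 °C → rt
Reagents that add atoms: none
Why: Fluoride-mediated desilylation, in which buffered HF·pyridine cleaves the hindered secondary silyl ether through Si–F bond formation while the lactone, the aryl ether and the diene should tolerate these mildly acidic, non-nucleophilic conditions.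

Compound list
1 | methyl geranate, methyl (2E)-3,7-dimethylocta-2,6-dienoate | CC(C)=CCC/C(C)=C/C(=O)OC | starting material
2 | methyl (2E)-5-(5,5-dimethyl-1,2,4-trioxolan-3-yl)-3-methylpent-2-enoate (ozonide, racemic at the trioxolane carbon) | CC1(C)OOC(CC/C(C)=C/C(=O)OC)O1 | intermediate
3 | methyl (2E)-3-methyl-6-oxohex-2-enoate | O=CCC/C(C)=C/C(=O)OC | intermediate
4 | 3-methylbuta-1,2-diene | CC(C)=C=C | starting material
5 | (3-methylbut-2-en-1-yl)bis[(1R,2S,3R,5R)-2,6,6-trimethylbicyclo[3.1.1]heptan-3-yl]borane (prenylborane) | CC(C)=CCB([C@@H]1C[C@@H]2C[C@H]([C@H]1C)C2(C)C)[C@@H]1C[C@@H]2C[C@H]([C@H]1C)C2(C)C | intermediate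
6 | methyl (2E,6R)-6-{bis[(1R,2S,3R,5R)-2,6,6-trimethylbicyclo[3.1.1]heptan-3-yl]boranyloxy}-3,7,7-trimethylnona-2,8-dienoate (borinate) | C=CC(C)(C)[C@H](OB([C@@H]1C[C@@H]2C[C@H]([C@H]1C)C2(C)C)[C@@H]1C[C@@H]2C[C@H]([C@H]1C)C2(C)C)CC/C(C)=C/C(=O)OC | intermediate
7 | methyl (2E,6R)-6-hydroxy-3,7,7-trimethylnona-2,8-dienoate | C=CC(C)(C)[C@H](O)CC/C(C)=C/C(=O)OC | intermediate
8 | methyl (2E,6R)-6-(tert-butyldimethylsilyloxy)-3,7,7-trimethylnona-2,8-dienoate | C=CC(C)(C)[C@H](O[Si](C)(C)C(C)(C)C)CC/C(C)=C/C(=O)OC | intermediate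
9 | methyl (2E,6R)-6-(tert-butyldimethylsilyloxy)-8,9-dihydroxy-3,7,7-trimethylnon-2-enoate (both C8 epimers) | OCC(O)C(C)(C)[C@H](O[Si](C)(C)C(C)(C)C)CC/C(C)=C/C(=O)OC | intermediate
10 | methyl (2E,6R)-6-(tert-butyldimethylsilyloxy)-3,7,7-trimethyl-8-oxooct-2-enoate | O=CC(C)(C)[C@H](O[Si](C)(C)C(C)(C)C)CC/C(C)=C/C(=O)OC | intermediate
11 | iodoform | IC(I)I | starting material
12 | (iodomethanediyl)bis(dichlorochromium), THF-solvated geminal dichromium carbenoid of trivalent chromium | IC([Cr](Cl)Cl)[Cr](Cl)Cl | intermediate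
13 | methyl (2E,6R,8E)-6-(tert-butyldimethylsilyloxy)-9-iodo-3,7,7-trimethylnona-2,8-dienoate | I/C=C/C(C)(C)[C@H](O[Si](C)(C)C(C)(C)C)CC/C(C)=C/C(=O)OC | intermediate
14 | tributyl(propa-1,2-dien-1-yl)stannane | C=C=C[Sn](CCCC)(CCCC)CCCC | starting material
15 | methyl (2E,6R,8E)-6-(tert-butyldimethylsilyloxy)-3,7,7-trimethyldodeca-2,8,10,11-tetraenoate | C=C=C/C=C/C(C)(C)[C@H](O[Si](C)(C)C(C)(C)C)CC/C(C)=C/C(=O)OC | intermediate
16 | methyl (1R,4aS,6R,8aR)-6-(tert-butyldimethylsilyloxy)-5,5,8a-trimethyl-2-methylidene-1,2,4a,5,6,7,8,8a-octahydronaphthalene-1-carboxylate | C=C1C=C[C@@H]2C(C)(C)[C@H](O[Si](C)(C)C(C)(C)C)CC[C@@]2(C)[C@@H]1C(=O)OC | intermediate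
17 | [(1R,4aS,6R,8aR)-6-(tert-butyldimethylsilyloxy)-5,5,8a-trimethyl-2-methylidene-1,2,4a,5,6,7,8,8a-octahydronaphthalen-1-yl]methanol | C=C1C=C[C@@H]2C(C)(C)[C@H](O[Si](C)(C)C(C)(C)C)CC[C@@]2(C)[C@@H]1CO | intermediate
18 | umbelliferone, 7-hydroxy-2H-chromen-2-one | O=c1ccc2ccc(O)cc2o1 | starting material
19 | 7-{[(1R,4aS,6R,8aR)-6-(tert-butyldimethylsilyloxy)-5,5,8a-trimethyl-2-methylidene-1,2,4a,5,6,7,8,8a-octahydronaphthalen-1-yl]methoxy}-2H-chromen-2-one | C=C1C=C[C@@H]2C(C)(C)[C@H](O[Si](C)(C)C(C)(C)C)CC[C@@]2(C)[C@@H]1COc1ccc2ccc(=O)oc2c1 | intermediate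
20 | 7-{[(1R,4aS,6R,8aR)-6-hydroxy-5,5,8a-trimethyl-2-methylidene-1,2,4a,5,6,7,8,8a-octahydronaphthalen-1-yl]methoxy}-2H-chromen-2-one | C=C1C=C[C@@H]2C(C)(C)[C@H](O)CC[C@@]2(C)[C@@H]1COc1ccc2ccc(=O)oc2c1 | target

Total step count: 10. Longest linear sequence: 10 steps, from methyl geranate 1 to target 20.

Steps most likely to fail

1. Step 7. The β,β-disubstituted enoate may react too slowly even when complexed, so that oligomerisation of the vinylallene or Lewis acid-induced loss of the silyl group overtakes cycloaddition. The methyl/methyl contact in the trans-fused transition state may also erode endo and facial selectivity. Heating in toluene with BHT would be a mere change of conditions. The fallback changes the activating group to a formyl group. It sets out from 15: reduction with iBu2AlH (CH2Cl2, −78 °C) gives the allylic alcohol (2E,6R,8E)-6-(tert-butyldimethylsilyloxy)-3,7,7-trimethyldodeca-2,8,10,11-tetraen-1-ol F1. Oxidation with MnO2 (CH2Cl2, rt) gives the enal (2E,6R,8E)-6-(tert-butyldimethylsilyloxy)-3,7,7-trimethyldodeca-2,8,10,11-tetraenal F2. This much more electrophilic dienophile, complexed with Me2AlCl at −78 °C, should undergo the known Lewis acid-promoted trienal intramolecular Diels–Alder reaction with strong endo preference to give the bicyclic aldehyde (1R,4aS,6R,8aR)-6-(tert-butyldimethylsilyloxy)-5,5,8a-trimethyl-2-methylidene-1,2,4a,5,6,7,8,8a-octahydronaphthalene-1-carbaldehyde F3. This is reduced directly with NaBH4 (MeOH, −20 °C), before C9 can epimerise or the alkene can move into conjugation, and the route is rejoined at 17.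

2. Step 6. Transfer of the allenyl group from tin may occur with allylic transposition, giving a propargyl-coupled enyne, or the vinylallene may oligomerise on the palladium catalyst. The fallback builds the allene by reductive 1,3-transposition of a propargylic alcohol. It sets out from 13: Sonogashira coupling with prop-2-yn-1-ol (Pd(PPh3)2Cl2, CuI, Et3N, THF, rt) gives the enynol methyl (2E,6R,8E)-6-(tert-butyldimethylsilyloxy)-12-hydroxy-3,7,7-trimethyldodeca-2,8-dien-10-ynoate F4. Myers allene synthesis (PPh3, DEAD, 2-nitrobenzenesulfonohydrazide, THF, −15 °C → rt) first gives the Mitsunobu product methyl (2E,6R,8E)-6-(tert-butyldimethylsilyloxy)-3,7,7-trimethyl-12-[1-(2-nitrobenzenesulfonyl)hydrazin-1-yl]dodeca-2,8-dien-10-ynoate F5. On warming this loses the sulfinic acid to give the propargylic diazene methyl (2E,6R,8E)-6-(tert-butyldimethylsilyloxy)-12-diazenyl-3,7,7-trimethyldodeca-2,8-dien-10-ynoate F6, which expels N2 in a retro-ene step and returns to the route at 15.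

3. Step 9. Displacement at the β-branched C11 may be too slow, so that the activated alcohol eliminates towards C9 (a cross-conjugated triene) or alkylates the hydrazide instead of the phenol. The fallback forms the aryl–oxygen bond instead of the alkyl–oxygen bond. It sets out from 17: palladium-catalysed C–O cross-coupling with bought 7-bromo-2H-chromen-2-one (Pd2(dba)3, a bulky di-tert-butyl biaryl phosphine such as RockPhos, Cs2CO3, toluene, 90 °C), a known etherification of primary alcohols with electron-poor aryl bromides, should give 19 directly, where the route is rejoined.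

Further compounds
F1 | step 7 | (2E,6R,8E)-6-(tert-butyldimethylsilyloxy)-3,7,7-trimethyldodeca-2,8,10,11-tetraen-1-ol | C=C=C/C=C/C(C)(C)[C@H](O[Si](C)(C)C(C)(C)C)CC/C(C)=C/CO
F2 | step 7 | (2E,6R,8E)-6-(tert-butyldimethylsilyloxy)-3,7,7-trimethyldodeca-2,8,10,11-tetraenal | C=C=C/C=C/C(C)(C)[C@H](O[Si](C)(C)C(C)(C)C)CC/C(C)=C/C=O
F3 | step 7 | (1R,4aS,6R,8aR)-6-(tert-butyldimethylsilyloxy)-5,5,8a-trimethyl-2-methylidene-1,2,4a,5,6,7,8,8a-octahydronaphthalene-1-carbaldehyde | C=C1C=C[C@@H]2C(C)(C)[C@H](O[Si](C)(C)C(C)(C)C)CC[C@@]2(C)[C@@H]1C=O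
F4 | step 6 | methyl (2E,6R,8E)-6-(tert-butyldimethylsilyloxy)-12-hydroxy-3,7,7-trimethyldodeca-2,8-dien-10-ynoate | OCC#C/C=C/C(C)(C)[C@H](O[Si](C)(C)C(C)(C)C)CC/C(C)=C/C(=O)OC
F5 | step 6 | methyl (2E,6R,8E)-6-(tert-butyldimethylsilyloxy)-3,7,7-trimethyl-12-[1-(2-nitrobenzenesulfonyl)hydrazin-1-yl]dodeca-2,8-dien-10-ynoate | NN(CC#C/C=C/C(C)(C)[C@H](O[Si](C)(C)C(C)(C)C)CC/C(C)=C/C(=O)OC)S(=O)(=O)c1ccccc1[N+](=O)[O-]
F6 | step 6 | methyl (2E,6R,8E)-6-(tert-butyldimethylsilyloxy)-12-diazenyl-3,7,7-trimethyldodeca-2,8-dien-10-ynoate | N=NCC#C/C=C/C(C)(C)[C@H](O[Si](C)(C)C(C)(C)C)CC/C(C)=C/C(=O)OC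
F0 | step 9 | none | none
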